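**Retrosynthetic overview**
1. The ten-membered ring is closed last, at C4–C5, by a cathodic nickel-catalysed acyl–alkenyl coupling of a seco thioester/alkenyl iodide; then C4 reduction, acetylation, C17 equilibration and desilylation.
2. The γ-lactone and the 11,12-oxirane come from a double hydroxyl-directed epoxidation of a C9 dienyl carbinol, followed by opening of the 7,8-epoxide by the C19 ester (inversion at C7).
3. C8–C9 is made by a nickel-catalysed reductive coupling of a ring A aldehyde with an enyne ester (Felkin–Anh control at C9).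
4. The ring A aldehyde comes from (S)-carvone: C6 formylation/methylation (C1), chelation-controlled thioacetate aldol (C2), Criegee rearrangement (C14 acetate), allylindium hydroxymethylation (C10).
5. The enyne ester comes from 2-butyne-1,4-diol. Ring order: cyclohexene (bought) → oxirane → γ-lactone → ten-membered carbocycle.

Assumption: briarane numbering (C1–C20) is used for all intermediates, β is the ring A face that carries CH3-15, and C17 is carried as a 1:1 epimer mixture from step 14 to step 23 (no stereo tag at that centre in those SMILES).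

**Step 1**
Reactants: 1 (S)-(+)-carvone
Product: 2 (5R)-6-(hydroxymethylidene)carvone (chelated enol of 6-formylcarvone)
Conditions: NaH, HCO2Et, cat. EtOH, THF, 0 °C → rt; aq. HCl work-up
Reagents that add atoms: ethyl formate, CCOC=O
Why: Claisen formylation at the α′-CH2 of the enone (the future C1) gives the stabilised β-keto-aldehyde enolate, with no new stereocentre and the bought carvone centre (future C14) untouched.

**Step 2**
Reactants: 2 (5R)-6-(hydroxymethylidene)carvone
Product: 3 (1R,6R)-1,3-dimethyl-2-oxo-6-(prop-1-en-2-yl)cyclohex-3-ene-1-carbaldehyde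
Conditions: MeI, K2CO3, acetone, rt
Reagents that add atoms: iodomethane, CI
Why: C-alkylation of the β-keto-aldehyde enolate, in which MeI enters anti to the neighbouring isopropenyl group and so sets the quaternary C1 (CH3-15 β, formyl carbon C2 α).

**Step 3**
Reactants: 3 (1R,6R)-1,3-dimethyl-2-oxo-6-(prop-1-en-2-yl)cyclohex-3-ene-1-carbaldehyde
Product: 5 S-ethyl (3R)-3-[(1R,6R)-1,3-dimethyl-2-oxo-6-(prop-1-en-2-yl)cyclohex-3-en-1-yl]-3-(triethylsilyloxy)propanethioate, via bromomagnesium aldolate 4 (not isolated)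
Conditions: EtSC(O)CH3, LiN(SiMe3)2, THF, −78 °C; MgBr2·OEt2; add 3, CH2Cl2/THF, −78 °C; then TESOTf, 2,6-lutidine, −78 → 0 °C
Reagents that add atoms: S-ethyl thioacetate, CCSC(C)=O; triethylsilyl trifluoromethanesulfonate, CC[Si](CC)(CC)OS(=O)(=O)C(F)(F)F
Why: chelation-controlled acetate aldol addition in which Mg bridges the aldehyde and C10 ketone oxygens and the thioester enolate attacks the aldehyde from the side of the small C1 methyl, giving the (2R) carbinol, which is trapped in the same flask as its TES ether.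

**Step 4**
Reactants: 5 S-ethyl thioester TES ether (isopropenyl enone)
Product: 7 S-ethyl (3R)-3-[(1R,6S)-6-acetoxy-1,3-dimethyl-2-oxocyclohex-3-en-1-yl]-3-(triethylsilyloxy)propanethioate, via α-methoxy hydroperoxide 6 (not isolated)
Conditions: O3, CH2Cl2/MeOH, NaHCO3, −78 °C (Sudan red 7B end point); then Ac2O, Et3N, DMAP, 0 → 40 °C
Reagents that add atoms: ozone, O=[O+][O-]
Why: selective ozonolysis of the electron-rich isopropenyl group (the enone alkene is spared) followed by Criegee rearrangement of the peracetate, in which the ring carbon migrates to oxygen with retention, so the bought centre becomes the 14α-acetate.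

**Step 5**
Reactants: 7 14α-acetoxy enone thioester
Product: 8 C10 allylic alcohol (10α-OH; C11=C12 alkene kept)
Conditions: NaBH4, CeCl3·7H2O, MeOH, −78 °C
Reagents that add atoms: none
Why: Luche 1,2-reduction of the enone with hydride from the less hindered β-face (thioester and acetate survive at −78 °C); this carbinol configuration is erased again in step 7.

**Step 6**
Reactants: 8 C10 allylic alcohol
Product: 9 C10 allylic methyl carbonate
Conditions: ClCO2Me, pyridine, DMAP (cat.), CH2Cl2, 0 °C → rt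
Reagents that add atoms: methyl chloroformate, COC(Cl)=O
Why: O-acylation of the only free hydroxyl installs the leaving group for π-allyl formation, with no stereocentre changed.

**Step 7**
Reactants: 9 C10 allylic methyl carbonate
Product: 10 10β-(hydroxymethyl) compound (C9 carbinol; H-10 α; C11=C12 alkene)
Conditions: Pd(PPh3)4 (5 mol %), InI, aq. HCHO, THF, rt
Reagents that add atoms: formaldehyde, C=O
Why: umpolung Barbier allylation in which the π-allylpalladium from the carbonate is transmetalated to an allylindium (In at the less hindered C12) that adds to formaldehyde at the γ-carbon C10 through a six-membered transition state on the β-face, opposite the α-oriented C1 side chain and C14 acetate, which sets C10 (C9 β, H α) and leaves the alkene at C11=C12.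

**Step 8**
Reactants: 10 10β-(hydroxymethyl) compound
Product: 11 ring A aldehyde (C9 = CHO on C10β)
Conditions: Dess–Martin periodinane, NaHCO3, CH2Cl2, 0 °C
Reagents that add atoms: none
Why: buffered Dess–Martin oxidation of the primary alcohol under neutral conditions keeps the α-stereocentre C10 and the β,γ-alkene in place (the aldehyde is used at once).

**Step 9**
Reactants: 12 2-butyne-1,4-diol
Product: 13 4-(tert-butyldiphenylsilyloxy)but-2-yn-1-ol
Conditions: TBDPSCl (0.3 equiv), imidazole, DMF, 0 °C → rt (diol in excess)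
Reagents that add atoms: tert-butyl(chloro)diphenylsilane, CC(C)(C)[Si](Cl)(c1ccccc1)c1ccccc1
Why: statistical monosilylation of a symmetric diol protects the future C16 hydroxyl; there is no stereocentre.

**Step 10**
Reactants: 13 4-(tert-butyldiphenylsilyloxy)but-2-yn-1-ol
Product: 14 (Z)-4-(tert-butyldiphenylsilyloxy)-3-(triethylsilyl)but-2-en-1-ol
Conditions: Et3SiH, [Cp*Ru(MeCN)3]PF6 (2 mol %), CH2Cl2, 0 °C → rt
Reagents that add atoms: triethylsilane, CC[SiH](CC)CC
Why: ruthenium-catalysed trans-hydrosilylation of a propargylic alcohol puts silicon on the carbon distal to the free hydroxyl (C5), and the trans addition fixes the alkene geometry (silicon, the later C4 position, cis to C7).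

**Step 11**
Reactants: 14 (Z)-vinylsilane alcohol
Product: 15 (Z)-4-(tert-butyldiphenylsilyloxy)-3-(triethylsilyl)but-2-enal
Conditions: MnO2, CH2Cl2, rt
Reagents that add atoms: none
Why: MnO2 oxidation of the allylic alcohol to the enal under neutral conditions keeps the alkene geometry.

**Step 12**
Reactants: 15 (Z)-silyl enal
Product: 16 (Z)-tert-butyldiphenyl{[2-(triethylsilyl)pent-2-en-4-yn-1-yl]oxy}silane
Conditions: Me3SiCHN2, LiN(iPr)2, THF, −78 → 0 °C
Reagents that add atoms: trimethylsilyldiazomethane, C[Si](C)(C)C=[N+]=[N-]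
Why: Colvin homologation (1,2-addition, Peterson-type loss of silanolate, 1,2-H shift of the alkylidene carbene) turns the aldehyde into the terminal alkyne C7≡C8 without the alcoholic base that would add to an enal.

**Step 13**
Reactants: 16 terminal enyne
Product: 17 tert-butyl (Z)-7-(tert-butyldiphenylsilyloxy)-6-(triethylsilyl)hept-5-en-3-ynoate
Conditions: N2CHCO2tBu, CuI (5 mol %), MeCN, rt
Reagents that add atoms: tert-butyl diazoacetate, CC(C)(C)OC(=O)C=[N+]=[N-]
Why: CuI-catalysed coupling of a terminal alkyne with a diazoacetate (copper acetylide/carbene C–H insertion) gives the 3-alkynoate and so attaches C17 and C19.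

**Step 14**
Reactants: 17 tert-butyl 3-alkynoate
Product: 19 tert-butyl (Z)-7-(tert-butyldiphenylsilyloxy)-2-methyl-6-(triethylsilyl)hept-5-en-3-ynoate (racemic), via lithium ester enolate 18 (not isolated)
Conditions: LiN(iPr)2, THF, −78 °C; then MeI, −78 °C
Reagents that add atoms: iodomethane, CI
Why: kinetic α-alkylation of the ester enolate introduces CH3-18; C17 is formed racemic here and is corrected thermodynamically in step 23.

**Step 15**
Reactants: 11 ring A aldehyde; 19 enyne ester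
Product: 20 C9 dienyl carbinol (C8–C9 bond; 9-OH anti to C1; (7E,5Z)-diene; C17 epimers)
Conditions: Ni(cod)2 (10 mol %), PBu3 (20 mol %), Et3B, EtOAc, rt
Reagents that add atoms: none
Why: nickel-catalysed reductive aldehyde–enyne coupling (oxanickelacycle, then ethyl transfer and β-hydride delivery) forms the C–C bond at the alkyne carbon distal to the alkene (C8) with cis addition of H and carbon, giving the (7E) alkene, and the aldehyde reacts in the Felkin–Anh sense with the quaternary C1 anti to the incoming carbon, which sets C9.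

**Step 16**
Reactants: 20 C9 dienyl carbinol
Product: 22 7,8:11β,12β-bis-epoxy alcohol, via 7,8-epoxy alcohol 21 (not isolated)
Conditions: VO(acac)2 (10 mol %), t-BuOOH (2.5 equiv, decane), CH2Cl2, 0 °C → rt
Reagents that add atoms: tert-butyl hydroperoxide, CC(C)(C)OO
Why: hydroxyl-directed vanadium epoxidation, in which the C9–OH first delivers oxygen to the allylic C7=C8 alkene with erythro selectivity enforced by A(1,2) strain against the C8 substituent (sets C8 and, for now, C7) and then, as a homoallylic director, to the β-face of C11=C12 (sets C11 and C12), while the remote silylated alkene is left.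

**Step 17**
Reactants: 22 bis-epoxy alcohol
Product: 23 8-hydroxy-18,7-lactone (γ-lactone; 8-OH; C5 vinylsilane; C17 epimers)
Conditions: CSA (10 mol %), CH2Cl2, 0 °C
Reagents that add atoms: none
Why: acid-catalysed epoxy-ester lactonisation in which the tert-butyl ester carbonyl opens the allylic epoxide carbon C7 in a five-membered transition state with inversion (isobutene is lost), fixing C7 and leaving the tertiary 8-OH, while the less activated 11,12-epoxide survives.

**Step 18**
Reactants: 23 hydroxy lactone vinylsilane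
Product: 24 alkenyl iodide seco-thioester (C5–I cis to C7)
Conditions: NIS, MeCN/ClCH2CN (4:1), 0 °C → rt, dark
Reagents that add atoms: N-iodosuccinimide, O=C1CCC(=O)N1I
Why: ipso-iododesilylation of the vinylsilane with retention of the alkene geometry unmasks the alkenyl iodide after the nickel step of step 15, and no other nucleophilic alkene is left at this stage.

**Step 19**
Reactants: 24 alkenyl iodide seco-thioester
Product: 25 macrocyclic C4 enone (ten-membered ring; 2-OTES; 9-OH; 16-OTBDPS)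
Conditions: NiBr2(dme) (20 mol %), 4,4′-di-tert-butyl-2,2′-bipyridine (24 mol %), nBu4NBr, DMA/THF, undivided cell, Zn anode, Ni-foam cathode, constant current 3 mA, 2.5 F/mol, syringe-pump addition (final 2 mM), rt
Reagents that add atoms: none
Why: Proposed new method: cathodically generated zerovalent nickel inserts into the alkenyl C–I bond, one-electron reduction gives an alkenyl monovalent nickel species that adds oxidatively into the thioester C(acyl)–S bond (anode-derived Zn2+ binds the thiolate), and C–C reductive elimination closes the ten-membered ring at C4–C5 with retention of the (5Z) geometry and no new stereocentre; the closest known reactions are nickel-catalysed reductive ketone syntheses from thioesters and organic halides with Zn or Mn powder and nickel-electroreductive cross-electrophile couplings, neither shown as a cathodic ring closure of an alkenyl iodide onto an S-alkyl thioester.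

**Step 20**
Reactants: 25 macrocyclic C4 enone
Product: 26 macrocyclic β-hydroxy enone (2-OH free)
Conditions: HF·pyridine, pyridine, THF, 0 °C
Reagents that add atoms: none
Why: buffered fluoride cleavage of the secondary TES ether (TBDPS ether, epoxide and lactone are kept) frees the C2 hydroxyl needed to direct step 21.

**Step 21**
Reactants: 26 macrocyclic β-hydroxy enone
Product: 27 2,4-anti diol (4-OH)
Conditions: Me4NBH(OAc)3, MeCN/AcOH (1:1), −30 °C
Reagents that add atoms: none
Why: Evans–Saksena reduction in which the C2 alkoxy(acetoxy)borohydride delivers hydride to the C4 ketone intramolecularly through a chair transition state, giving the 1,3-anti diol and so setting C4.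

**Step 22**
Reactants: 27 2,4-anti diol
Product: 28 2,4,9,14-tetraacetate 16-TBDPS ether (C17 epimers)
Conditions: Ac2O, pyridine, DMAP (cat.), CH2Cl2, 0 °C → rt
Reagents that add atoms: acetic anhydride, CC(=O)OC(C)=O
Why: acetylation of the three secondary hydroxyls (C2, C4, C9), with the tertiary 8-OH left free for steric reasons.

**Step 23**
Reactants: 28 tetraacetate (C17 epimers)
Product: 29 tetraacetate 16-TBDPS ether with CH3-18 cis to 8-OH (single C17 epimer)
Conditions: DBU, toluene, 60 °C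
Reagents that add atoms: none
Why: base-mediated epimerisation α to the lactone carbonyl converges both C17 epimers on the thermodynamic one, with CH3-18 trans to the bulky C9 branch on C8 (cis to 8-OH), which sets C17.

**Step 24**
Reactants: 29 tetraacetate 16-TBDPS ether
Product: 30 CNP0104124.1 (target)
Conditions: Bu4NF, AcOH (1:1), THF, 0 °C → rt
Reagents that add atoms: none
Why: buffered fluoride desilylation frees the primary C16 hydroxyl without acetate migration, epoxide opening or lactone cleavage.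

**Compound list**
1 | (S)-(+)-carvone | CC(=C)[C@H]1CC=C(C)C(=O)C1 | starting material
2 | (5R)-6-(hydroxymethylidene)carvone (chelated enol of 6-formylcarvone) | CC(=C)[C@H]1CC=C(C)C(=O)/C1=C\O | intermediate
3 | (1R,6R)-1,3-dimethyl-2-oxo-6-(prop-1-en-2-yl)cyclohex-3-ene-1-carbaldehyde (CH3-15 β; CHO = C2 α, cis to isopropenyl) | CC(=C)[C@H]1CC=C(C)C(=O)[C@@]1(C)C=O | intermediate
4 | bromomagnesium aldolate of 3 with S-ethyl thioacetate ((2R)-alkoxide) | CCSC(=O)C[C@@H](O[Mg]Br)[C@]1(C)C(=O)C(C)=CC[C@@H]1C(C)=C | intermediate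
5 | S-ethyl (3R)-3-[(1R,6R)-1,3-dimethyl-2-oxo-6-(prop-1-en-2-yl)cyclohex-3-en-1-yl]-3-(triethylsilyloxy)propanethioate | CCSC(=O)C[C@@H](O[Si](CC)(CC)CC)[C@]1(C)C(=O)C(C)=CC[C@@H]1C(C)=C | intermediate
6 | α-methoxy hydroperoxide from 5 (C14 side chain C(CH3)(OCH3)OOH, both epimers at that carbon) | CCSC(=O)C[C@@H](O[Si](CC)(CC)CC)[C@]1(C)C(=O)C(C)=CC[C@@H]1C(C)(OC)OO | intermediate
7 | S-ethyl (3R)-3-[(1R,6S)-6-acetoxy-1,3-dimethyl-2-oxocyclohex-3-en-1-yl]-3-(triethylsilyloxy)propanethioate (14α-acetate) | CCSC(=O)C[C@@H](O[Si](CC)(CC)CC)[C@]1(C)C(=O)C(C)=CC[C@@H]1OC(C)=O | intermediate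
8 | C10 allylic alcohol of 7 (10α-OH, C11=C12 alkene) | CCSC(=O)C[C@@H](O[Si](CC)(CC)CC)[C@]1(C)[C@H](O)C(C)=CC[C@@H]1OC(C)=O | intermediate
9 | C10 methyl carbonate of 8 | CCSC(=O)C[C@@H](O[Si](CC)(CC)CC)[C@]1(C)[C@H](OC(=O)OC)C(C)=CC[C@@H]1OC(C)=O | intermediate
10 | 10β-(hydroxymethyl) compound (C9H2OH cis to CH3-15, H-10 α, C11=C12 alkene, 14α-OAc, (2R)-OTES thioester side chain) | CCSC(=O)C[C@@H](O[Si](CC)(CC)CC)[C@]1(C)[C@@H](CO)C(C)=CC[C@@H]1OC(C)=O | intermediate
11 | ring A aldehyde (as 10 with C9 = CHO) | CCSC(=O)C[C@@H](O[Si](CC)(CC)CC)[C@]1(C)[C@@H](C=O)C(C)=CC[C@@H]1OC(C)=O | intermediate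
12 | 2-butyne-1,4-diol | OCC#CCO | starting material
13 | 4-(tert-butyldiphenylsilyloxy)but-2-yn-1-ol | OCC#CCO[Si](c1ccccc1)(c1ccccc1)C(C)(C)C | intermediate
14 | (Z)-4-(tert-butyldiphenylsilyloxy)-3-(triethylsilyl)but-2-en-1-ol | OC/C=C(/CO[Si](c1ccccc1)(c1ccccc1)C(C)(C)C)[Si](CC)(CC)CC | intermediate
15 | (Z)-4-(tert-butyldiphenylsilyloxy)-3-(triethylsilyl)but-2-enal | O=C/C=C(/CO[Si](c1ccccc1)(c1ccccc1)C(C)(C)C)[Si](CC)(CC)CC | intermediate
16 | (Z)-tert-butyldiphenyl{[2-(triethylsilyl)pent-2-en-4-yn-1-yl]oxy}silane | C#C/C=C(/CO[Si](c1ccccc1)(c1ccccc1)C(C)(C)C)[Si](CC)(CC)CC | intermediate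
17 | tert-butyl (Z)-7-(tert-butyldiphenylsilyloxy)-6-(triethylsilyl)hept-5-en-3-ynoate | CC(C)(C)OC(=O)CC#C/C=C(/CO[Si](c1ccccc1)(c1ccccc1)C(C)(C)C)[Si](CC)(CC)CC | intermediate
18 | lithium enolate of 17 | [Li]OC(OC(C)(C)C)=CC#C/C=C(/CO[Si](c1ccccc1)(c1ccccc1)C(C)(C)C)[Si](CC)(CC)CC | intermediate
19 | tert-butyl (Z)-7-(tert-butyldiphenylsilyloxy)-2-methyl-6-(triethylsilyl)hept-5-en-3-ynoate (racemic at C17) | CC(C#C/C=C(/CO[Si](c1ccccc1)(c1ccccc1)C(C)(C)C)[Si](CC)(CC)CC)C(=O)OC(C)(C)C | intermediate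
20 | C9 dienyl carbinol (C8–C9 bond; 9-OH anti to C1; (7E,5Z)-diene; C5–SiEt3; C8 bears CH(CH3)CO2tBu; C17 epimers) | CCSC(=O)C[C@@H](O[Si](CC)(CC)CC)[C@]1(C)[C@@H]([C@@H](O)/C(=C/C=C(/CO[Si](c2ccccc2)(c2ccccc2)C(C)(C)C)[Si](CC)(CC)CC)C(C)C(=O)OC(C)(C)C)C(C)=CC[C@@H]1OC(C)=O | intermediate
21 | 7,8-epoxy alcohol (epoxide erythro to 9-OH; C11=C12 alkene still present) | CCSC(=O)C[C@@H](O[Si](CC)(CC)CC)[C@]1(C)[C@@H]([C@@H](O)[C@@]3(C(C)C(=O)OC(C)(C)C)O[C@@H]3/C=C(/CO[Si](c2ccccc2)(c2ccccc2)C(C)(C)C)[Si](CC)(CC)CC)C(C)=CC[C@@H]1OC(C)=O | intermediate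
22 | 7,8:11β,12β-bis-epoxy alcohol | CCSC(=O)C[C@@H](O[Si](CC)(CC)CC)[C@]1(C)[C@@H]([C@@H](O)[C@@]3(C(C)C(=O)OC(C)(C)C)O[C@@H]3/C=C(/CO[Si](c2ccccc2)(c2ccccc2)C(C)(C)C)[Si](CC)(CC)CC)[C@@]2(C)O[C@H]2C[C@@H]1OC(C)=O | intermediate
23 | 8-hydroxy-18,7-lactone (C7, C8, C9 as in the target; C5 vinylsilane; C17 epimers) | CCSC(=O)C[C@@H](O[Si](CC)(CC)CC)[C@]1(C)[C@@H]([C@@H](O)[C@@]3(O)[C@H](/C=C(/CO[Si](c2ccccc2)(c2ccccc2)C(C)(C)C)[Si](CC)(CC)CC)OC(=O)C3C)[C@@]2(C)O[C@H]2C[C@@H]1OC(C)=O | intermediate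
24 | alkenyl iodide seco-thioester (C5–I cis to C7) | CCSC(=O)C[C@@H](O[Si](CC)(CC)CC)[C@]1(C)[C@@H]([C@@H](O)[C@@]3(O)[C@H](/C=C(/CO[Si](c2ccccc2)(c2ccccc2)C(C)(C)C)I)OC(=O)C3C)[C@@]2(C)O[C@H]2C[C@@H]1OC(C)=O | intermediate
25 | macrocyclic C4 enone (2-OTES, 9-OH, 16-OTBDPS, C17 epimers) | CC(=O)O[C@H]1C[C@@H]2O[C@]2(C)[C@@H]2[C@@H](O)[C@@]3(O)[C@H](/C=C(/CO[Si](c4ccccc4)(c4ccccc4)C(C)(C)C)C(=O)C[C@@H](O[Si](CC)(CC)CC)[C@@]12C)OC(=O)C3C | intermediate
26 | macrocyclic β-hydroxy enone (2-OH) | CC(=O)O[C@H]1C[C@@H]2O[C@]2(C)[C@@H]2[C@@H](O)[C@@]3(O)[C@H](/C=C(/CO[Si](c4ccccc4)(c4ccccc4)C(C)(C)C)C(=O)C[C@@H](O)[C@@]12C)OC(=O)C3C | intermediate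
27 | 2,4-anti diol (2,4,8,9-tetraol 14-acetate 16-TBDPS ether) | CC(=O)O[C@H]1C[C@@H]2O[C@]2(C)[C@@H]2[C@@H](O)[C@@]3(O)[C@H](/C=C(/CO[Si](c4ccccc4)(c4ccccc4)C(C)(C)C)[C@H](O)C[C@@H](O)[C@@]12C)OC(=O)C3C | intermediate
28 | 2,4,9,14-tetraacetate 16-TBDPS ether (C17 epimers) | CC(=O)O[C@H]1C[C@@H]2O[C@]2(C)[C@@H]2[C@@H](OC(C)=O)[C@@]3(O)[C@H](/C=C(/CO[Si](c4ccccc4)(c4ccccc4)C(C)(C)C)[C@H](OC(C)=O)C[C@@H](OC(C)=O)[C@@]12C)OC(=O)C3C | intermediate
29 | 2,4,9,14-tetraacetate 16-TBDPS ether, single C17 epimer (CH3-18 cis to 8-OH) | CC(=O)O[C@H]1C[C@@H]2O[C@]2(C)[C@@H]2[C@@H](OC(C)=O)[C@@]3(O)[C@H](/C=C(/CO[Si](c4ccccc4)(c4ccccc4)C(C)(C)C)[C@H](OC(C)=O)C[C@@H](OC(C)=O)[C@@]12C)OC(=O)[C@@H]3C | intermediate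
30 | CNP0104124.1 (2,4,9,14-tetraacetoxy-11β,12β-epoxy-8,16-dihydroxybriar-5(Z)-en-18,7-olide) | CC(=O)O[C@H]1C[C@@H]2O[C@]2(C)[C@@H]2[C@@H](OC(C)=O)[C@@]3(O)[C@H](/C=C(/CO)[C@H](OC(C)=O)C[C@@H](OC(C)=O)[C@@]12C)OC(=O)[C@@H]3C | target

**Step count and risks**
Total: 24 steps. Longest linear sequence: 18 steps (1 → 30 through steps 1–8 and 15–24); the enyne branch (steps 9–14) adds 6.

Step 19 (proposed new ring closure). It may give proto-deiodination, oligomers or ionisation of the allylic lactone instead of the ketone. The fallback sets out from 23 and comes back at 25. The thioester of 23 is reduced to the aldehyde by Fukuyama reduction (Et3SiH, Pd/C, acetone) to give the seco aldehyde F1. Iododesilylation as in step 18 gives the iodo aldehyde F2. An intramolecular Nozaki–Hiyama–Kishi reaction (CrCl2, NiCl2 cat., DMSO/THF, high dilution) closes the ring to the C4 allylic alcohols F3 as an epimer mixture. MnO2 oxidises only the allylic carbinol and delivers enone 25.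

Step 15 (aldehyde–enyne coupling). Regiochemistry at the hindered alkyne carbon, the Felkin–Anh ratio at C9 and the tolerance of the thioester towards zerovalent nickel are uncertain. The fallback sets out from 11 and 16 and comes back at 20. The lithium acetylide of 16 (BuLi, THF, −78 °C) adds to 11 in the Felkin–Anh sense to give the propargylic alcohol F4. Hydroxyl-directed trans-hydrostannation (Bu3SnH, [Cp*RuCl]4, CH2Cl2) puts tin on the proximal carbon C8 and gives the alkenylstannane F5. Iodine at −78 °C gives the alkenyl iodide F6 with retention. Palladium-catalysed coupling with the Reformatsky reagent BrZnCH(CH3)CO2tBu (Pd(dba)2, P(t-Bu)3, THF) installs C17–C19 and gives 20.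

Step 21 (directed reduction inside the ten-membered ring). The ring may prevent the chair delivery and give the wrong C4 epimer. The fallback sets out from 26 and comes back at 28. Non-directed Luche reduction (NaBH4, CeCl3·7H2O, MeOH, −78 °C) is taken to give the 4-epi alcohol F7. Mitsunobu reaction with acetic acid (PPh3, DIAD, toluene) inverts the allylic C4 carbinol and gives the 4-acetate F8 with the natural configuration. Acetylation of the C2 and C9 hydroxyls (Ac2O, pyridine, DMAP) gives 28.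

**Further compounds**
F1 | step 19 | seco aldehyde (C4 = CHO; C5 vinylsilane; lactone and epoxide as in 23) | O=CC[C@@H](O[Si](CC)(CC)CC)[C@]1(C)[C@@H]([C@@H](O)[C@@]3(O)[C@H](/C=C(/CO[Si](c2ccccc2)(c2ccccc2)C(C)(C)C)[Si](CC)(CC)CC)OC(=O)C3C)[C@@]2(C)O[C@H]2C[C@@H]1OC(C)=O
F2 | step 19 | iodo aldehyde (C4 = CHO; C5–I) | O=CC[C@@H](O[Si](CC)(CC)CC)[C@]1(C)[C@@H]([C@@H](O)[C@@]3(O)[C@H](/C=C(/CO[Si](c2ccccc2)(c2ccccc2)C(C)(C)C)I)OC(=O)C3C)[C@@]2(C)O[C@H]2C[C@@H]1OC(C)=O
F3 | step 19 | macrocyclic C4 allylic alcohols (both C4 epimers; 2-OTES) | CC(=O)O[C@H]1C[C@@H]2O[C@]2(C)[C@@H]2[C@@H](O)[C@@]3(O)[C@H](/C=C(/CO[Si](c4ccccc4)(c4ccccc4)C(C)(C)C)C(O)C[C@@H](O[Si](CC)(CC)CC)[C@@]12C)OC(=O)C3C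
F4 | step 15 | C9 propargylic alcohol (C8≡C7 alkyne; 9-OH anti to C1) | CCSC(=O)C[C@@H](O[Si](CC)(CC)CC)[C@]1(C)[C@@H]([C@@H](O)C#C/C=C(/CO[Si](c2ccccc2)(c2ccccc2)C(C)(C)C)[Si](CC)(CC)CC)C(C)=CC[C@@H]1OC(C)=O
F5 | step 15 | C8 alkenylstannane (Bu3Sn on C8, cis to C6) | CCSC(=O)C[C@@H](O[Si](CC)(CC)CC)[C@]1(C)[C@@H]([C@@H](O)/C(=C/C=C(/CO[Si](c2ccccc2)(c2ccccc2)C(C)(C)C)[Si](CC)(CC)CC)[Sn](CCCC)(CCCC)CCCC)C(C)=CC[C@@H]1OC(C)=O
F6 | step 15 | C8 alkenyl iodide (I on C8, cis to C6) | CCSC(=O)C[C@@H](O[Si](CC)(CC)CC)[C@]1(C)[C@@H]([C@@H](O)/C(=C/C=C(/CO[Si](c2ccccc2)(c2ccccc2)C(C)(C)C)[Si](CC)(CC)CC)I)C(C)=CC[C@@H]1OC(C)=O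
F7 | step 21 | 4-epi diol (2,4-syn) | CC(=O)O[C@H]1C[C@@H]2O[C@]2(C)[C@@H]2[C@@H](O)[C@@]3(O)[C@H](/C=C(/CO[Si](c4ccccc4)(c4ccccc4)C(C)(C)C)[C@@H](O)C[C@@H](O)[C@@]12C)OC(=O)C3C
F8 | step 21 | 4-acetate with natural C4 configuration (2-OH and 9-OH free) | CC(=O)O[C@H]1C[C@@H]2O[C@]2(C)[C@@H]2[C@@H](O)[C@@]3(O)[C@H](/C=C(/CO[Si](c4ccccc4)(c4ccccc4)C(C)(C)C)[C@H](OC(C)=O)C[C@@H](O)[C@@]12C)OC(=O)C3C
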